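Compound numbers used throughout (names and SMILES in the list after the steps): 1 3,5-dimethoxyphenol; 3 prenyl bromide; 6 the symmetric prenylated phenol; 13 the silyl triflate; 14 the arylacetate; 15 methyl formate; 17 the hydroxyacrylate; 18 the aryne; 20 the annulation product; 22 the 5-hydroxy isoflavone; 24 the target.

## Analysis of the target

The target 24 is an isoflavone: a chromen-4-one (benzo ring A fused to pyranone ring C) with a 2,4,5-trimethoxyphenyl group (ring B) at C3. Ring A is fully substituted: 5-OH, 6-prenyl, 7-OMe and 8-OH, with C4a bound to the C4 carbonyl and C8a bound to O1. There is no stereocenter, and the prenyl double bond carries two identical methyl groups, so no configuration has to be set. The sensitive parts are the 5,8-hydroquinone (air oxidises it to the quinone), the prenyl double bond beside the 5-hydroxyl (acid closes a chroman, electrophiles and oxidants add) and the pyranone (hydroxide attacks C2 and opens ring C). The difficulty is the order of four different substituents on ring A relative to O1 and C4. A classical ring C closure from a 2,6-dioxygenated aryl ketone must tell the C5 oxygen from the C8a oxygen, and a wrong choice gives the 8-prenyl isomer. The strategy rests on C8a and C4a: two neighbouring carbons of ring A that carry O1 and C4, substituents which one bifunctional partner can deliver to an aryne spanning C4a–C8a. The C5 oxygen beside that triple bond decides the orientation, provided C8 is still C–H.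

## Retrosynthetic reasoning

24 to 22: the C8–O bond is cut first. With oxygen at C8, both carbons flanking the C4a–C8a bond would carry alkoxy groups and the two ends of an aryne could not be told apart. As C–H, C8 is the only free position of ring A and lies para to the 5-hydroxyl, which is where an Elbs oxidation of the 5-phenoxide puts oxygen. The forward step has to spare the prenyl group and ring B.

22 to 20: the 5-O–CH3 bond is cut, so the 5-hydroxyl is carried as a methyl ether. An acetal at O5 would come off more gently, but with methyl on both O5 and O7 the ring A precursor descends from phenol 6, which has a mirror plane, so its two ortho positions are equivalent and the later silylation has no regiochemical question. Of the five methoxy groups in 20, only the peri one can form a six-membered chelate with the C4 carbonyl, so a chelating magnesium halide can remove it alone and without protic acid.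

20 to 13 + 17: O1–C8a and C4–C4a are cut together. Both bonds end on adjacent ring carbons, so ring A becomes aryne 18 (from silyl triflate 13) and ring C comes complete from the enol of formylacetate 17: its oxygen becomes O1, its ester carbon C4, and ring B is already attached. The forward reaction needs oxygen (not carbon) of the enolate to add at C8a, and the resulting C4a anion to reach the ester.

17 to 14 + 15: the C2–C3 bond of ring C (formyl carbon to the benzylic carbon) is cut. This is a crossed Claisen condensation of arylacetate 14 with methyl formate 15, which cannot enolise.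

13 to 6: the O–S and C–Si bonds are cut. Phenol 6 is converted into carbamate 7, which directs lithiation to its ortho position for silylation to 11. Base-induced carbamate cleavage and triflation then give 13 without acid, which the electron-rich C–Si bond would not survive.

6 to 1 + 3: the aryl–CH2 bond is cut. In silyl ether 2 the bulky silyloxy group neither directs nor admits lithiation beside it, so an alkyllithium removes the proton between the two methoxy groups. Allylation with 3 gives 5, and desilylation gives 6.

## Alternatives that were turned down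

Alternative 1: Ring C is cut at C3–C4 and O1–C2. Forward, enamine A3 of the ring B acetaldehyde is C-acylated by 2-acetoxybenzoyl chloride A2; after acetate cleavage the C8a phenoxide adds to C2 and expels the amine, giving A1. For it: the reaction type is established isoflavone chemistry, and A1 already carries the C8 oxygen, so no late C–H oxidation next to a prenyl group is needed. On both points it is stronger than the chosen route. Against it: A2 is a hexasubstituted benzene whose two oxygens ortho to the acyl carbon (C5 and C8a) must be differentiated as acetal and acetate. That is the very 6-prenyl/8-prenyl ambiguity of this ring, and the ring offers no handle for it. The acid chloride also has to be made beside two acid-labile acetals and a prenyl group, and A3 comes from an electron-rich arylacetaldehyde that self-condenses easily. Compared with the chosen route, the difficulty moves into a long linear preparation of A2. In the chosen route 13 comes in six steps from a symmetric phenol and the aryne polarity decides which oxygen becomes O1, at the price of two steps after ring closure.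

Alternative 2: C2–C3 is cut, C2 being the methylene carbon of a MOM ether on O8a. Forward, a dirhodium carboxylate catalyst converts α-diazo deoxybenzoin A5 into a C3 carbene that attacks the OCH2O unit. C2–C3 forms, the 2-methoxyisoflavanone loses its methoxy group and A4 results. For it: a protecting-group carbon is used as C2, the metal is catalytic, and the C8 oxygen is present early, which the chosen route cannot offer. Against it: an aryl acyl carbene held beside an aryl alkyl ether is expected to form the five-membered oxonium ylide at O8a faster than the six-membered C–H insertion. A 1,2-shift of the methoxymethyl group would then give a 2,2-disubstituted benzofuran-3-one. The prenyl double bond and the silyl ether C–H bonds are further carbene acceptors. A5 again needs ring A with every oxygen differentiated, plus diazo transfer to a ketone with two ortho substituents. Compared with the chosen route: once the deoxybenzoin behind A5 exists with a free 8a-hydroxyl, a one-carbon electrophile closes ring C by known chemistry, so the carbene step adds risk without saving steps. The chosen route needs no differentiated deoxybenzoin.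

Alternative 3: Ring B is cut. Forward, 3-ethynylchromone A7, the zerovalent chromium carbene complex A8 and one carbonyl ligand combine in a Dötz benzannulation (bonds C5'–C6', C1'–C2', C2'–C3') to the 2-hydroxy-4,5-dimethoxyphenyl compound A6. For it: the benzannulation regiochemistry (larger alkyne substituent beside the new hydroxyl) fits, and the 2'-oxygen emerges differentiated, which the target does not need. Against it: ring B is the one part that can be bought intact, so the key step is spent on the easy ring. A7 would come from iodochromone A9, which a single cross-coupling with a ring B organometallic would turn into the protected isoflavone directly. A8 is a stoichiometric, labile complex, the alkyne is conjugated to the chromone, and a further O-methylation follows. Compared with the chosen route, it is longer and leaves the whole ring A problem inside A9.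

Key step: step 8

Assumption: 17 is drawn as its hydrogen-bonded Z-enol; it equilibrates with the E-enol and the aldehyde, and its cesium enolate is taken to react from the chelated Z geometry.

## Route

Step 1
Reactants: 1 3,5-dimethoxyphenol
Product: 2 (3,5-dimethoxyphenoxy)tri(propan-2-yl)silane
Conditions: i-Pr3SiCl, imidazole, DMF, rt
Reagents that add atoms: chlorotri(propan-2-yl)silane, CC(C)[Si](Cl)(C(C)C)C(C)C
Why: Silyl ether formation; the bulky, non-coordinating silyloxy group blocks lithiation at its own ortho positions in step 2.

Step 2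
Reactants: 2 (3,5-dimethoxyphenoxy)tri(propan-2-yl)silane; 3 prenyl bromide (1-bromo-3-methylbut-2-ene)
Product: 5 [3,5-dimethoxy-4-(3-methylbut-2-enyl)phenoxy]tri(propan-2-yl)silane, via aryllithium 4 (not isolated)
Conditions: n-BuLi, THF, 0 °C to rt; CuBr·SMe2 (10 mol %), 3, −78 °C to rt
Reagents that add atoms: none
Why: Directed ortho-metalation at the only position flanked by two methoxy groups, then copper-catalysed SN2 allylation, which should give the linear prenyl group.

Step 3
Reactants: 5 [3,5-dimethoxy-4-(3-methylbut-2-enyl)phenoxy]tri(propan-2-yl)silane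
Product: 6 3,5-dimethoxy-4-(3-methylbut-2-enyl)phenol
Conditions: Bu4NF, wet THF, 0 °C
Reagents that add atoms: none
Why: Fluoride desilylation of an aryl silyl ether; nothing else in 5 responds to fluoride.

Step 4
Reactants: 6 3,5-dimethoxy-4-(3-methylbut-2-enyl)phenol
Product: 7 3,5-dimethoxy-4-(3-methylbut-2-enyl)phenyl N-(propan-2-yl)carbamate
Conditions: i-PrNCO, Et3N (cat.), CH2Cl2, rt
Reagents that add atoms: isopropyl isocyanate, CC(C)N=C=O
Why: Amine-catalysed addition of a phenol to an isocyanate; the carbamate is the directing group for step 5 and is removable by base in step 6.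

Step 5
Reactants: 7 3,5-dimethoxy-4-(3-methylbut-2-enyl)phenyl N-(propan-2-yl)carbamate
Product: 11 3,5-dimethoxy-4-(3-methylbut-2-enyl)-2-(trimethylsilyl)phenyl N-(propan-2-yl)carbamate, via N-silyl carbamate 8 (not isolated), via ortho-lithiated carbamate 9 (not isolated), via N-silyl C-silyl carbamate 10 (not isolated)
Conditions: t-BuMe2SiOTf, TMEDA, Et2O, 0 °C to rt; n-BuLi, TMEDA, −78 °C; Me3SiCl, −78 °C to rt; aq. NaHSO4
Reagents that add atoms: chlorotrimethylsilane, C[Si](C)(C)Cl
Why: Carbamate-directed ortho-lithiation after in-flask N-silylation (which masks N–H and suppresses the anionic ortho-Fries shift), with silyl chloride quench; the two ortho positions of 7 are equivalent by symmetry, and the N–Si bond is hydrolysed on work-up.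

Step 6
Reactants: 11 3,5-dimethoxy-4-(3-methylbut-2-enyl)-2-(trimethylsilyl)phenyl N-(propan-2-yl)carbamate
Product: 13 3,5-dimethoxy-4-(3-methylbut-2-enyl)-2-(trimethylsilyl)phenyl trifluoromethanesulfonate, via silyl phenol 12 (not isolated)
Conditions: Et2NH, DBU, MeCN, 40 °C; then PhNTf2, rt
Reagents that add atoms: N-phenylbis(trifluoromethanesulfonimide), O=S(=O)(N(c1ccccc1)S(=O)(=O)C(F)(F)F)C(F)(F)F
Why: E1cB cleavage of the N-monosubstituted carbamate (the isocyanate is trapped by Et2NH) and triflation of the phenoxide in the same flask; no acid is present, so the aryl–silicon bond should survive.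

Step 7
Reactants: 14 methyl 2-(2,4,5-trimethoxyphenyl)acetate; 15 methyl formate
Product: 17 methyl (Z)-3-hydroxy-2-(2,4,5-trimethoxyphenyl)prop-2-enoate, via sodium enolate 16 (not isolated)
Conditions: NaH, HCO2Me (excess), THF, 0 °C to rt; then 1 M HCl, 0 °C
Reagents that add atoms: none
Why: Crossed Claisen condensation with a non-enolisable formate, driven by formation of the stabilised enolate 16; acidification should give the chelated Z-enol.

Step 8
Reactants: 13 3,5-dimethoxy-4-(3-methylbut-2-enyl)-2-(trimethylsilyl)phenyl trifluoromethanesulfonate; 17 methyl (Z)-3-hydroxy-2-(2,4,5-trimethoxyphenyl)prop-2-enoate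
Product: 20 5,7-dimethoxy-6-(3-methylbut-2-enyl)-3-(2,4,5-trimethoxyphenyl)chromen-4-one, via aryne 18 (not isolated), via aryl anion 19 (not isolated)
Conditions: CsF (4 equiv), THF, 65 °C, slow addition of 13 (1.3 equiv)
Reagents that add atoms: none
Why: Proposed new method: CsF attacks silicon in 13 and triflate leaves, giving aryne 18; the cesium enolate of 17 adds through its terminal oxygen at C8a, the aryne carbon remote from the C5 methoxy group, and the aryl anion 19, placed at C4a beside that inductively stabilising oxygen, attacks the ester carbonyl five atoms away and expels methoxide (6-exo-trig addition–elimination), so that O1–C8a and C4–C4a form and ring C closes in one operation. The closest known reaction type is the fluoride-induced annulation of arynes with salicylate esters to xanthones; here the phenoxide is replaced by the enolate of a formylacetate, which has not been shown and which can also react at carbon. The regioselectivity (oxygen at C8a, anion at C4a) rests on the C5 alkoxy group, as in additions to 3-methoxybenzyne. O-arylation should be favoured over C-arylation because the enolate carbon is fully substituted and shielded by the ortho-methoxy aryl group and the cesium enolate is loosely paired, but C-arylation followed by aldehyde capture (formal insertion into the C–CHO bond) is the main competitor. Cyclisation requires the Z geometry of 19, which the chelated enolate provides; an E adduct could only be protonated. No stereocenter is formed.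

Step 9
Reactants: 20 5,7-dimethoxy-6-(3-methylbut-2-enyl)-3-(2,4,5-trimethoxyphenyl)chromen-4-one
Product: 22 5-hydroxy-7-methoxy-6-(3-methylbut-2-enyl)-3-(2,4,5-trimethoxyphenyl)chromen-4-one, via magnesium chelate 21 (not isolated)
Conditions: MgI2·OEt2 (3 equiv), THF, 65 °C, argon, dark; then 1 M HCl, 0 °C
Reagents that add atoms: none
Why: Chelation-controlled demethylation: magnesium bridges the C4 carbonyl and the peri 5-oxygen and iodide removes only that methyl group by SN2; the other four methoxy groups cannot form the six-membered chelate, and no protic acid is present to add across the prenyl double bond (a reaction type known on prenylated 5-methoxyflavanones).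

Step 10
Reactants: 22 5-hydroxy-7-methoxy-6-(3-methylbut-2-enyl)-3-(2,4,5-trimethoxyphenyl)chromen-4-one
Product: 24 5,8-dihydroxy-7-methoxy-6-(3-methylbut-2-enyl)-3-(2,4,5-trimethoxyphenyl)chromen-4-one, via aryl sulfate 23 (not isolated)
Conditions: K2S2O8, aq. KOH, pyridine, 0 °C to rt; then HCl (pH 1), Na2SO3, THF–H2O, 45 °C, N2
Reagents that add atoms: potassium peroxydisulfate, [K+].[K+].[O-]S(=O)(=O)OOS(=O)(=O)[O-]
Why: Elbs persulfate oxidation: the 5-phenoxide is attacked by peroxydisulfate at C8, the only free position and para to the phenoxide oxygen; mild acid hydrolysis of the aryl sulfate (S–O cleavage) under sulfite should release the hydroquinone, as known for 5-hydroxy-7-methoxy flavones and isoflavones.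

## Compound list

1 | 3,5-dimethoxyphenol | COc1cc(O)cc(OC)c1 | starting material
2 | (3,5-dimethoxyphenoxy)tri(propan-2-yl)silane | COc1cc(O[Si](C(C)C)(C(C)C)C(C)C)cc(OC)c1 | intermediate
3 | prenyl bromide (1-bromo-3-methylbut-2-ene) | CC(C)=CCBr | starting material
4 | [2,6-dimethoxy-4-tri(propan-2-yl)silyloxyphenyl]lithium | COc1cc(O[Si](C(C)C)(C(C)C)C(C)C)cc(OC)c1[Li] | intermediate
5 | [3,5-dimethoxy-4-(3-methylbut-2-enyl)phenoxy]tri(propan-2-yl)silane | COc1cc(O[Si](C(C)C)(C(C)C)C(C)C)cc(OC)c1CC=C(C)C | intermediate
6 | 3,5-dimethoxy-4-(3-methylbut-2-enyl)phenol | COc1cc(O)cc(OC)c1CC=C(C)C | intermediate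
7 | 3,5-dimethoxy-4-(3-methylbut-2-enyl)phenyl N-(propan-2-yl)carbamate | COc1cc(OC(=O)NC(C)C)cc(OC)c1CC=C(C)C | intermediate
8 | 3,5-dimethoxy-4-(3-methylbut-2-enyl)phenyl N-[tert-butyl(dimethyl)silyl]-N-(propan-2-yl)carbamate | COc1cc(OC(=O)N(C(C)C)[Si](C)(C)C(C)(C)C)cc(OC)c1CC=C(C)C | intermediate
9 | 2-lithio derivative of 8 | COc1cc(OC(=O)N(C(C)C)[Si](C)(C)C(C)(C)C)c([Li])c(OC)c1CC=C(C)C | intermediate
10 | 3,5-dimethoxy-4-(3-methylbut-2-enyl)-2-(trimethylsilyl)phenyl N-[tert-butyl(dimethyl)silyl]-N-(propan-2-yl)carbamate | COc1cc(OC(=O)N(C(C)C)[Si](C)(C)C(C)(C)C)c([Si](C)(C)C)c(OC)c1CC=C(C)C | intermediate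
11 | 3,5-dimethoxy-4-(3-methylbut-2-enyl)-2-(trimethylsilyl)phenyl N-(propan-2-yl)carbamate | COc1cc(OC(=O)NC(C)C)c([Si](C)(C)C)c(OC)c1CC=C(C)C | intermediate
12 | 3,5-dimethoxy-4-(3-methylbut-2-enyl)-2-(trimethylsilyl)phenol (present as its DBU-H salt) | COc1cc(O)c([Si](C)(C)C)c(OC)c1CC=C(C)C | intermediate
13 | 3,5-dimethoxy-4-(3-methylbut-2-enyl)-2-(trimethylsilyl)phenyl trifluoromethanesulfonate | COc1cc(OS(=O)(=O)C(F)(F)F)c([Si](C)(C)C)c(OC)c1CC=C(C)C | intermediate
14 | methyl 2-(2,4,5-trimethoxyphenyl)acetate | COC(=O)Cc1cc(OC)c(OC)cc1OC | starting material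
15 | methyl formate | COC=O | starting material
16 | sodium (Z)-3-methoxy-3-oxo-2-(2,4,5-trimethoxyphenyl)prop-1-en-1-olate | COC(=O)/C(=C\[O-])c1cc(OC)c(OC)cc1OC.[Na+] | intermediate
17 | methyl (Z)-3-hydroxy-2-(2,4,5-trimethoxyphenyl)prop-2-enoate | COC(=O)/C(=C\O)c1cc(OC)c(OC)cc1OC | intermediate
18 | 3,5-dimethoxy-4-(3-methylbut-2-enyl)benzyne (1,2-didehydrobenzene) | COC1=CC#CC(OC)=C1CC=C(C)C | intermediate
19 | methyl (Z)-3-[2-cesio-3,5-dimethoxy-4-(3-methylbut-2-enyl)phenoxy]-2-(2,4,5-trimethoxyphenyl)prop-2-enoate | COC(=O)/C(=C\Oc1cc(OC)c(CC=C(C)C)c(OC)c1[Cs])c1cc(OC)c(OC)cc1OC | intermediate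
20 | 5,7-dimethoxy-6-(3-methylbut-2-enyl)-3-(2,4,5-trimethoxyphenyl)chromen-4-one | COc1cc2occ(-c3cc(OC)c(OC)cc3OC)c(=O)c2c(OC)c1CC=C(C)C | intermediate
21 | iodomagnesium 5-phenoxide of 22 (chelated to the C4 carbonyl) | COc1cc2occ(-c3cc(OC)c(OC)cc3OC)c(=O)c2c(O[Mg]I)c1CC=C(C)C | intermediate
22 | 5-hydroxy-7-methoxy-6-(3-methylbut-2-enyl)-3-(2,4,5-trimethoxyphenyl)chromen-4-one | COc1cc2occ(-c3cc(OC)c(OC)cc3OC)c(=O)c2c(O)c1CC=C(C)C | intermediate
23 | potassium 5-hydroxy-7-methoxy-6-(3-methylbut-2-enyl)-4-oxo-3-(2,4,5-trimethoxyphenyl)chromen-8-yl sulfate | COc1c(OS(=O)(=O)[O-])c2occ(-c3cc(OC)c(OC)cc3OC)c(=O)c2c(O)c1CC=C(C)C.[K+] | intermediate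
24 | 5,8-dihydroxy-7-methoxy-6-(3-methylbut-2-enyl)-3-(2,4,5-trimethoxyphenyl)chromen-4-one | COc1cc(OC)c(-c2coc3c(O)c(OC)c(CC=C(C)C)c(O)c3c2=O)cc1OC | target

## Step count and least certain steps

Total step count: 10. Longest linear sequence: 9 steps (steps 1 to 6, then 8, 9 and 10); step 7 is the one-step side branch.

Step 8 (key step). Most likely to go wrong: the enolate may attack through carbon instead of oxygen, after which the aryl anion is captured by the aldehyde and the C–CHO bond is cleaved. The enolate may also react from the E geometry, so that the aryl anion is protonated instead of cyclising, or un-ionised enol may protonate the anion early. The fallback sets out from 13 and 14 and returns at 20, using known chemistry. Ester 14 is saponified (LiOH, THF–H2O) to 2-(2,4,5-trimethoxyphenyl)acetic acid F1. F1 is heated with 13 and CsF in THF at 125 °C in a sealed vessel; this is the known insertion of arynes into the C–O bond of carboxylic acids. The carboxylate has no nucleophilic carbon, adds at C8a, and the acyl group is handed to C4a through a four-membered adduct, giving 1-[6-hydroxy-2,4-dimethoxy-3-(3-methylbut-2-enyl)phenyl]-2-(2,4,5-trimethoxyphenyl)ethanone F2. Heating F2 with Me2NCH(OMe)2 in toluene at 100 °C closes ring C by the classical one-carbon insertion and gives 20.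

Step 10. Most likely to go wrong: hydroxide may open ring C at C2 during the long alkaline reaction, conversion may be low as is usual for persulfate oxidations, the 5-hydroxyl may add across the prenyl double bond during acid hydrolysis of the sulfate, and the hydroquinone may be oxidised by air. The fallback sets out from 22 and returns at 24. 22 is oxidised with ON(SO3K)2 (KH2PO4 buffer, acetone–water, rt) to 7-methoxy-6-(3-methylbut-2-enyl)-3-(2,4,5-trimethoxyphenyl)chromene-4,5,8-trione F3, and F3 is reduced with aqueous Na2S2O4 (EtOAc–H2O, rt) to 24, with no strong acid or base.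

Step 9. Most likely to go wrong: traces of iodine or HI from MgI2 may cyclise the prenyl group onto the emerging 5-oxygen, or the reaction may be slow because the buttressed 5-methoxy group is twisted, with loss of a second methyl group (2'-OMe) on forcing. The fallback replaces the methyl ether by an acetal; it sets out from 3 and 17 and returns at 22.
- 5-Methoxyresorcinol F4 is mono-protected (MOMCl, i-Pr2NEt, statistical) to 3-methoxy-5-(methoxymethoxy)phenol F5 and silylated to [3-methoxy-5-(methoxymethoxy)phenoxy]tri(propan-2-yl)silane F6.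
- F6 is lithiated between the acetal and the methoxy group and allylated with 3 to [3-methoxy-5-(methoxymethoxy)-4-(3-methylbut-2-enyl)phenoxy]tri(propan-2-yl)silane F7, which is desilylated to 3-methoxy-5-(methoxymethoxy)-4-(3-methylbut-2-enyl)phenol F8.
- F8 is converted into 3-methoxy-5-(methoxymethoxy)-4-(3-methylbut-2-enyl)phenyl N-(propan-2-yl)carbamate F9 and silylated as in step 5 to 5-methoxy-3-(methoxymethoxy)-4-(3-methylbut-2-enyl)-2-(trimethylsilyl)phenyl N-(propan-2-yl)carbamate F10. Silylation is expected beside the acetal, the stronger co-director, but this is no longer fixed by symmetry.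
- F10 is cleaved and triflated as in step 6 to 5-methoxy-3-(methoxymethoxy)-4-(3-methylbut-2-enyl)-2-(trimethylsilyl)phenyl trifluoromethanesulfonate F11.
- F11 is annulated with 17 as in step 8 to 7-methoxy-5-(methoxymethoxy)-6-(3-methylbut-2-enyl)-3-(2,4,5-trimethoxyphenyl)chromen-4-one F12, and 1 M HCl in MeOH at rt removes the peri acetal to give 22.

Step 5. Most likely to go wrong: ortho-lithiation may be slow because the flanking methoxy group is pushed toward the reacting site, so that deprotonation of the benzylic and allylic CH2 of the prenyl group competes. The fallback sets out from 6 and returns at 13. 6 is brominated (N-bromosuccinimide, CH2Cl2, −78 °C; the two ortho positions are equivalent) to 2-bromo-3,5-dimethoxy-4-(3-methylbut-2-enyl)phenol F13 and O-silylated ((Me3Si)2NH, THF, 65 °C) to [2-bromo-3,5-dimethoxy-4-(3-methylbut-2-enyl)phenoxy]trimethylsilane F14. n-BuLi (THF, −78 °C) then effects bromine–lithium exchange and a retro-Brook 1,3 shift of silicon from oxygen to carbon, and the lithium phenoxide of 12 is triflated in the same flask with PhNTf2 to 13.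

## Further compounds

F1 | step 8 | 2-(2,4,5-trimethoxyphenyl)acetic acid | OC(=O)Cc1cc(OC)c(OC)cc1OC
F2 | step 8 | 1-[6-hydroxy-2,4-dimethoxy-3-(3-methylbut-2-enyl)phenyl]-2-(2,4,5-trimethoxyphenyl)ethanone | COc1cc(O)c(C(=O)Cc2cc(OC)c(OC)cc2OC)c(OC)c1CC=C(C)C
F3 | step 10 | 7-methoxy-6-(3-methylbut-2-enyl)-3-(2,4,5-trimethoxyphenyl)chromene-4,5,8-trione | COC1=C(CC=C(C)C)C(=O)C2=C(OC=C(c3cc(OC)c(OC)cc3OC)C2=O)C1=O
F4 | step 9 | 5-methoxyresorcinol (5-methoxybenzene-1,3-diol) | COc1cc(O)cc(O)c1
F5 | step 9 | 3-methoxy-5-(methoxymethoxy)phenol | COCOc1cc(O)cc(OC)c1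
F6 | step 9 | [3-methoxy-5-(methoxymethoxy)phenoxy]tri(propan-2-yl)silane | COCOc1cc(OC)cc(O[Si](C(C)C)(C(C)C)C(C)C)c1
F7 | step 9 | [3-methoxy-5-(methoxymethoxy)-4-(3-methylbut-2-enyl)phenoxy]tri(propan-2-yl)silane | COCOc1cc(O[Si](C(C)C)(C(C)C)C(C)C)cc(OC)c1CC=C(C)C
F8 | step 9 | 3-methoxy-5-(methoxymethoxy)-4-(3-methylbut-2-enyl)phenol | COCOc1cc(O)cc(OC)c1CC=C(C)C
F9 | step 9 | 3-methoxy-5-(methoxymethoxy)-4-(3-methylbut-2-enyl)phenyl N-(propan-2-yl)carbamate | COCOc1cc(OC(=O)NC(C)C)cc(OC)c1CC=C(C)C
F10 | step 9 | 5-methoxy-3-(methoxymethoxy)-4-(3-methylbut-2-enyl)-2-(trimethylsilyl)phenyl N-(propan-2-yl)carbamate | COCOc1c([Si](C)(C)C)c(OC(=O)NC(C)C)cc(OC)c1CC=C(C)C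
F11 | step 9 | 5-methoxy-3-(methoxymethoxy)-4-(3-methylbut-2-enyl)-2-(trimethylsilyl)phenyl trifluoromethanesulfonate | C[Si](C)(C)c1c(OCOC)c(CC=C(C)C)c(OC)cc1OS(=O)(=O)C(F)(F)F
F12 | step 9 | 7-methoxy-5-(methoxymethoxy)-6-(3-methylbut-2-enyl)-3-(2,4,5-trimethoxyphenyl)chromen-4-one | COCOc1c(CC=C(C)C)c(OC)cc2occ(-c3cc(OC)c(OC)cc3OC)c(=O)c12
F13 | step 5 | 2-bromo-3,5-dimethoxy-4-(3-methylbut-2-enyl)phenol | COc1cc(O)c(Br)c(OC)c1CC=C(C)C
F14 | step 5 | [2-bromo-3,5-dimethoxy-4-(3-methylbut-2-enyl)phenoxy]trimethylsilane | COc1cc(O[Si](C)(C)C)c(Br)c(OC)c1CC=C(C)C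
A1 | alternative 1 | 7-methoxy-5,8-bis(methoxymethoxy)-6-(3-methylbut-2-enyl)-3-(2,4,5-trimethoxyphenyl)chromen-4-one | COCOc1c(CC=C(C)C)c(OC)c(OCOC)c2occ(-c3cc(OC)c(OC)cc3OC)c(=O)c12
A2 | alternative 1 | 2-acetoxy-4-methoxy-3,6-bis(methoxymethoxy)-5-(3-methylbut-2-enyl)benzoyl chloride | CC(=O)Oc1c(OCOC)c(OC)c(CC=C(C)C)c(OCOC)c1C(=O)Cl
A3 | alternative 1 | 4-[(E)-2-(2,4,5-trimethoxyphenyl)ethenyl]morpholine | COc1cc(OC)c(/C=C/N2CCOCC2)cc1OC
A4 | alternative 2 | 5,8-bis(tert-butyldimethylsilyloxy)-7-methoxy-6-(3-methylbut-2-enyl)-3-(2,4,5-trimethoxyphenyl)chromen-4-one | CC(C)(C)[Si](C)(C)Oc1c(CC=C(C)C)c(OC)c(O[Si](C)(C)C(C)(C)C)c2occ(-c3cc(OC)c(OC)cc3OC)c(=O)c12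
A5 | alternative 2 | 1-[3,6-bis(tert-butyldimethylsilyloxy)-4-methoxy-2-(methoxymethoxy)-5-(3-methylbut-2-enyl)phenyl]-2-diazo-2-(2,4,5-trimethoxyphenyl)ethanone | COCOc1c(O[Si](C)(C)C(C)(C)C)c(OC)c(CC=C(C)C)c(O[Si](C)(C)C(C)(C)C)c1C(=O)C(=[N+]=[N-])c1cc(OC)c(OC)cc1OC
A6 | alternative 3 | 3-(2-hydroxy-4,5-dimethoxyphenyl)-7-methoxy-5,8-bis(methoxymethoxy)-6-(3-methylbut-2-enyl)chromen-4-one | COCOc1c(CC=C(C)C)c(OC)c(OCOC)c2occ(-c3cc(OC)c(OC)cc3O)c(=O)c12
A7 | alternative 3 | 3-ethynyl-7-methoxy-5,8-bis(methoxymethoxy)-6-(3-methylbut-2-enyl)chromen-4-one | C#Cc1coc2c(OCOC)c(OC)c(CC=C(C)C)c(OCOC)c2c1=O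
A8 | alternative 3 | pentacarbonyl[methoxy(1-methoxyethenyl)methylidene]chromium, (CO)5Cr=C(OMe)C(OMe)=CH2 | COC(=C)C(OC)=[Cr](=C=O)(=C=O)(=C=O)(=C=O)=C=O
A9 | alternative 3 | 3-iodo-7-methoxy-5,8-bis(methoxymethoxy)-6-(3-methylbut-2-enyl)chromen-4-one | COCOc1c(CC=C(C)C)c(OC)c(OCOC)c2occ(I)c(=O)c12
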